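**Retrosynthetic overview**

- Ring C is closed last, by a catalyst-controlled oxa-Michael addition of a 2′-hydroxychalcone that forms O1–C2. The chalcone comes from a Claisen–Schmidt condensation of a ring A methyl ketone with MOM-protected 2,4,6-trihydroxybenzaldehyde (ring B, bought).
- The strategy rests on ring A being a phloroglucinol whose three oxygens must be told apart: O1 on C8a, next to the side chain on C8, and the hydroxyls on C5 and C7. A photochemical vinylketene benzannulation of a diazo enone with a siloxyalkyne forms C8a–C8, C7–C6 and C8a–C4a and leaves only the C8a hydroxyl free (C7 as silyl ether, C5 as MOM ether).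
- The siloxyalkyne comes from a terminal alkyne by acetylide oxidation and O-silylation, since an ester-homologation route would pass through a gamma-hydroxy ester that lactonises. Its stereocentre is set by Evans alkylation of an N-pent-4-ynoyl oxazolidinone with prenyl bromide.
- The diazo enone comes from butane-2,3-dione by enolate O-alkylation and detrifluoroacetylative diazo transfer.
- Order of rings: ring B from the start, ring A in step 9, ring C in step 16, deprotection last.

Key step: step 9

Remark on the chemistry: the thiourea of step 16 is defined as the pseudoenantiomer, quinidine- or quinine-derived, that delivers 2S; the sense is checked on a model chalcone.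

SC stands for the protected side chain (2R)-5-methyl-2-{2-[(triethylsilyl)oxy]propan-2-yl}hex-4-en-1-yl.

**Route**

Step 1
Reactants: 1 pent-4-ynoic acid; 2 (R)-4-benzyloxazolidin-2-one
Product: 4 (4R)-4-benzyl-3-(pent-4-ynoyl)oxazolidin-2-one, via pent-4-ynoic pivalic anhydride 3 (not isolated)
Conditions: PivCl, Et3N, THF, −20 °C; then 2, LiCl, −20 °C → rt
Reagents that add atoms: none
Why: N-acylation of the oxazolidinone through the mixed pivalic anhydride, with LiCl and Et3N activating the auxiliary, is a standard mild way to load an Evans auxiliary, and the terminal alkyne is inert.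

Step 2
Reactants: 4 (4R)-4-benzyl-3-(pent-4-ynoyl)oxazolidin-2-one; 5 prenyl bromide (1-bromo-3-methylbut-2-ene)
Product: 7 (4R)-4-benzyl-3-[(2R)-5-methyl-2-(prop-2-yn-1-yl)hex-4-enoyl]oxazolidin-2-one, via sodium Z-enolate 6 (not isolated)
Conditions: NaN(SiMe3)2, THF, −78 °C; 5, −78 → −40 °C
Reagents that add atoms: none
Why: Evans alkylation, in which the chelated (Z)-enolate is attacked by the reactive allylic bromide on the face opposite the benzyl group of the (R)-auxiliary, should set the side-chain stereocentre as R; the imide alpha-proton is far more acidic than the alkyne C–H.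

Step 3
Reactants: 7 (4R)-4-benzyl-3-[(2R)-5-methyl-2-(prop-2-yn-1-yl)hex-4-enoyl]oxazolidin-2-one
Product: 8 benzyl (2R)-5-methyl-2-(prop-2-yn-1-yl)hex-4-enoate
Conditions: BnOH, n-BuLi, THF, 0 °C; then 7, 0 °C
Reagents that add atoms: benzyl alcohol (used as lithium benzyloxide), OCc1ccccc1
Why: Lithium benzyloxide attacks the exocyclic imide carbonyl (standard transesterification of N-acyl oxazolidinones), which should give the ester without epimerisation and release the auxiliary for recovery.

Step 4
Reactants: 8 benzyl (2R)-5-methyl-2-(prop-2-yn-1-yl)hex-4-enoate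
Product: 10 (3R)-2,6-dimethyl-3-(prop-2-yn-1-yl)hept-5-en-2-ol, via methyl ketone 9 (not isolated)
Conditions: MeMgBr (excess), THF, 0 °C → rt
Reagents that add atoms: methylmagnesium bromide, C[Mg]Br
Why: Double Grignard addition to the ester through the methyl ketone builds the C(CH3)2OH group; the excess covers deprotonation of the alkyne, and carbonyl addition should outrun enolisation so that the adjacent centre is kept.

Step 5
Reactants: 10 (3R)-2,6-dimethyl-3-(prop-2-yn-1-yl)hept-5-en-2-ol
Product: 11 {[(3R)-2,6-dimethyl-3-(prop-2-yn-1-yl)hept-5-en-2-yl]oxy}triethylsilane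
Conditions: TESOTf, 2,6-lutidine, CH2Cl2, −78 → 0 °C
Reagents that add atoms: triethylsilyl trifluoromethanesulfonate, CC[Si](CC)(CC)OS(=O)(=O)C(F)(F)F
Why: A silyl triflate with a hindered pyridine base silylates even a tertiary alcohol; the ether is needed because a free hydroxyl would consume base in step 6 and add to the ketene in step 9.

Step 6
Reactants: 11 {[(3R)-2,6-dimethyl-3-(prop-2-yn-1-yl)hept-5-en-2-yl]oxy}triethylsilane
Product: 14 (4R)-7-methyl-4-{2-[(triethylsilyl)oxy]propan-2-yl}-1-[(triisopropylsilyl)oxy]oct-6-en-1-yne, via lithium acetylide 12 (not isolated), via lithium ynolate 13 (not isolated)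
Conditions: LiN(SiMe3)2, THF, −78 °C; LiOOtBu (from tBuOOH and LiN(SiMe3)2), −78 → 0 °C; TIPSOTf, −78 → 0 °C
Reagents that add atoms: tert-butyl hydroperoxide, CC(C)(C)OO; triisopropylsilyl trifluoromethanesulfonate, CC(C)[Si](C(C)C)(C(C)C)OS(=O)(=O)C(F)(F)F
Why: Oxidation of a lithium acetylide by lithium tert-butyl peroxide gives the lithium ynolate, which the bulky silyl triflate should trap on oxygen as the isolable triisopropylsilyl ynol ether; the stereocentre, the silyl ether and the alkene (inert to a nucleophilic peroxide) are untouched.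

Step 7
Reactants: 15 butane-2,3-dione
Product: 17 3-(methoxymethoxy)but-3-en-2-one, via potassium enolate 16 (not isolated)
Conditions: KN(SiMe3)2, THF/DMPU, −78 °C (15 added to the base); MOMCl, −78 → 0 °C
Reagents that add atoms: chloromethyl methyl ether, COCCl
Why: O-alkylation of a potassium enolate by the hard electrophile MOMCl should give the MOM enol ether; inverse addition at low temperature keeps free diketone away from its enolate and so suppresses self-aldol reaction.

Step 8
Reactants: 17 3-(methoxymethoxy)but-3-en-2-one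
Product: 20 1-diazo-3-(methoxymethoxy)but-3-en-2-one, via lithium enolate 18 (not isolated), via trifluoroacetyl diketone 19 (not isolated)
Conditions: LiN(SiMe3)2, THF, −78 °C; CF3CO2CH2CF3, −78 °C; NH4Cl work-up; then MsN3, Et3N, H2O, MeCN, rt
Reagents that add atoms: methanesulfonyl azide, CS(=O)(=O)N=[N+]=[N-]
Why: Detrifluoroacetylative diazo transfer, in which the enolate of the only enolisable position (the methyl group) is trifluoroacetylated and the activated 1,3-diketone takes the diazo group from the sulfonyl azide with loss of the trifluoroacetyl group; this avoids acylation of diazomethane, which would add to the enone.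

Step 9
Reactants: 20 1-diazo-3-(methoxymethoxy)but-3-en-2-one; 14 (4R)-7-methyl-4-{2-[(triethylsilyl)oxy]propan-2-yl}-1-[(triisopropylsilyl)oxy]oct-6-en-1-yne
Product: 25 5-(methoxymethoxy)-2-SC-3-[(triisopropylsilyl)oxy]phenol, via vinylketene 21 (not isolated), via vinylcyclobutenone 22 (not isolated), via dienylketene 23 (not isolated), via cyclohexadienone 24 (not isolated)
Conditions: hν (254 nm, low-pressure Hg lamp, Vycor), 20 added in portions to 14, degassed ClCH2CH2Cl, rt; then 80 °C
Reagents that add atoms: none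
Why: Irradiation expels N2 from 20 and Wolff rearrangement gives the 2-alkoxy vinylketene 21, whose carbonyl carbon is attacked by the alkyl-bearing, nucleophilic carbon of siloxyalkyne 14 in a [2+2] cycloaddition (bonds C8a–C8 and C7–C6) to give 4-vinylcyclobutenone 22. Heating opens 22 by four-electron electrocyclic cleavage to dienylketene 23, which closes ring A by six-electron electrocyclisation (bond C8a–C4a) to dienone 24, and tautomerisation should give phenol 25. The closest known reaction type is the photochemical (second-generation) Danheiser benzannulation of alpha-diazo enones with siloxyalkynes. Ring A is closed by a thermal disrotatory 6π electrocyclisation, and no stereocentre is created in the product, since the sp3 ring carbon of 22 is lost on aromatisation and the side-chain centre is not touched. The step needs the regiochemistry of the [2+2] addition, which the polarisation of the ynol ether secures so that the side chain ends ortho and the silyloxy group meta to the new hydroxyl, and it needs the ketene to choose the ynol ether over the trisubstituted alkene, which the far higher ketenophilicity of the siloxyalkyne secures. The only free hydroxyl of 25 is the one on C8a, the future O1.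

Step 10
Reactants: 25 5-(methoxymethoxy)-2-SC-3-[(triisopropylsilyl)oxy]phenol
Product: 27 2-hydroxy-6-(methoxymethoxy)-3-SC-4-[(triisopropylsilyl)oxy]benzaldehyde, via hydroxymethylphenol 26 (not isolated)
Conditions: MgCl2, Et3N, (CH2O)n, THF, reflux; NH4Cl work-up
Reagents that add atoms: paraformaldehyde (formaldehyde), C=O
Why: Magnesium-mediated ortho-formylation (Casnati–Skattebøl), in which the magnesium phenoxide delivers formaldehyde only to the ortho position, here the single free one (C4a), and a second formaldehyde oxidises the benzylic alkoxide by hydride transfer; the para position C6 should stay untouched.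

Step 11
Reactants: 27 2-hydroxy-6-(methoxymethoxy)-3-SC-4-[(triisopropylsilyl)oxy]benzaldehyde
Product: 28 2-(1-hydroxyethyl)-3-(methoxymethoxy)-6-SC-5-[(triisopropylsilyl)oxy]phenol (both carbinol epimers)
Conditions: MeMgBr (3 equiv), THF, −78 → 0 °C; NH4Cl work-up, crude used at once
Reagents that add atoms: methylmagnesium bromide, C[Mg]Br
Why: Grignard 1,2-addition to the salicylaldehyde (the first equivalent deprotonates the phenol) should give the benzylic alcohol as a mixture at the new carbinol centre, which is removed by oxidation in step 12.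

Step 12
Reactants: 28 2-(1-hydroxyethyl)-3-(methoxymethoxy)-6-SC-5-[(triisopropylsilyl)oxy]phenol
Product: 29 1-{2-hydroxy-6-(methoxymethoxy)-3-SC-4-[(triisopropylsilyl)oxy]phenyl}ethan-1-one
Conditions: activated MnO2 (excess), CH2Cl2, rt
Reagents that add atoms: none
Why: Activated MnO2 oxidises benzylic alcohols under neutral conditions and should leave the phenol, the silyl ethers, the MOM ether and the alkene alone, giving the hydrogen-bonded ortho-hydroxyaryl methyl ketone.

Step 13
Reactants: 29 1-{2-hydroxy-6-(methoxymethoxy)-3-SC-4-[(triisopropylsilyl)oxy]phenyl}ethan-1-one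
Product: 31 1-[2-hydroxy-4,6-bis(methoxymethoxy)-3-SC-phenyl]ethan-1-one, via dihydroxy ketone 30 (not isolated)
Conditions: Bu4NF (1.05 equiv), THF, 0 °C; then MOMCl, 0 °C → rt
Reagents that add atoms: chloromethyl methyl ether, COCCl
Why: Fluoride cleaves the aryl silyl ether para to the ketone within minutes (the tertiary alkyl silyl ether is far slower), and the ammonium phenoxide should be alkylated at O7 only, because the C8a hydroxyl is held in a hydrogen bond to the ketone; the exchange is made because an aryl silyl ether would not survive the hydroxide of step 15.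

Step 14
Reactants: 32 2,4,6-trihydroxybenzaldehyde
Product: 33 2,4,6-tris(methoxymethoxy)benzaldehyde
Conditions: NaH, DMF, 0 °C; MOMCl, 0 °C → rt
Reagents that add atoms: chloromethyl methyl ether, COCCl
Why: Williamson-type O-alkylation of the three phenoxides; NaH is chosen because the two ortho hydroxyls are hydrogen-bonded to the aldehyde and react sluggishly with amine bases.

Step 15
Reactants: 31 1-[2-hydroxy-4,6-bis(methoxymethoxy)-3-SC-phenyl]ethan-1-one; 33 2,4,6-tris(methoxymethoxy)benzaldehyde
Product: 35 (E)-1-[2-hydroxy-4,6-bis(methoxymethoxy)-3-SC-phenyl]-3-[2,4,6-tris(methoxymethoxy)phenyl]prop-2-en-1-one, via aldol adduct 34 (not isolated)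
Conditions: KOH, EtOH/H2O, rt; neutralised cold to pH 7
Reagents that add atoms: none
Why: Claisen–Schmidt condensation (aldol addition, then E1cB dehydration) with the non-enolisable aldehyde should give the (E)-chalcone, which stays open as its phenoxide under strong base; MOM and alkyl silyl ethers are stable to hydroxide.

Step 16
Reactants: 35 (E)-1-[2-hydroxy-4,6-bis(methoxymethoxy)-3-SC-phenyl]-3-[2,4,6-tris(methoxymethoxy)phenyl]prop-2-en-1-one
Product: 36 (2S)-5,7-bis(methoxymethoxy)-8-SC-2-[2,4,6-tris(methoxymethoxy)phenyl]-2,3-dihydro-4H-chromen-4-one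
Conditions: 1-[3,5-bis(trifluoromethyl)phenyl]-3-(6′-methoxycinchonan-9-yl)thiourea (20 mol %; 9-epi-quinidine or 9-epi-quinine series, chosen for the drawn C2 configuration), toluene, 0 °C → rt
Reagents that add atoms: none
Why: Organocatalytic enantioselective intramolecular oxa-Michael addition of a 2′-hydroxychalcone (6-endo-trig closure of ring C), in which the quinuclidine nitrogen activates the C8a hydroxyl as a general base while the thiourea binds the enone carbonyl, so that the phenol oxygen should be delivered to one face of the beta-carbon and C2 set as S under catalyst control; O1 is the only oxygen that can close because C5 carries a MOM ether.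

Step 17
Reactants: 36 (2S)-5,7-bis(methoxymethoxy)-8-SC-2-[2,4,6-tris(methoxymethoxy)phenyl]-2,3-dihydro-4H-chromen-4-one
Product: 37 (2S)-5,7-dihydroxy-8-[(2R)-2-(2-hydroxypropan-2-yl)-5-methylhex-4-en-1-yl]-2-(2,4,6-trihydroxyphenyl)-2,3-dihydro-4H-chromen-4-one (CNP0315763.1)
Conditions: HCl (3 M aq)/MeOH/THF, rt → 40 °C
Reagents that add atoms: none
Why: Acid-catalysed acetal exchange should remove the five MOM ethers and the triethylsilyl ether in one operation; the mildest acid strength and temperature that complete the reaction are used to spare the tertiary alcohol, the alkene and the C2 centre.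

**Compound list**

1 | pent-4-ynoic acid | C#CCCC(=O)O | starting material
2 | (R)-4-benzyloxazolidin-2-one | O=C1N[C@H](Cc2ccccc2)CO1 | starting material
3 | pent-4-ynoic pivalic anhydride | C#CCCC(=O)OC(=O)C(C)(C)C | intermediate
4 | (4R)-4-benzyl-3-(pent-4-ynoyl)oxazolidin-2-one | C#CCCC(=O)N1[C@H](Cc2ccccc2)COC1=O | intermediate
5 | prenyl bromide (1-bromo-3-methylbut-2-ene) | CC(C)=CCBr | starting material
6 | sodium (Z)-enolate of 4 | C#CC/C=C(\O[Na])N1[C@H](Cc2ccccc2)COC1=O | intermediate
7 | (4R)-4-benzyl-3-[(2R)-5-methyl-2-(prop-2-yn-1-yl)hex-4-enoyl]oxazolidin-2-one | CC(C)=CC[C@H](CC#C)C(=O)N1[C@H](Cc2ccccc2)COC1=O | intermediate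
8 | benzyl (2R)-5-methyl-2-(prop-2-yn-1-yl)hex-4-enoate | CC(C)=CC[C@H](CC#C)C(=O)OCc1ccccc1 | intermediate
9 | (3R)-6-methyl-3-(prop-2-yn-1-yl)hept-5-en-2-one | CC(C)=CC[C@H](CC#C)C(C)=O | intermediate
10 | (3R)-2,6-dimethyl-3-(prop-2-yn-1-yl)hept-5-en-2-ol | CC(C)=CC[C@H](CC#C)C(C)(C)O | intermediate
11 | {[(3R)-2,6-dimethyl-3-(prop-2-yn-1-yl)hept-5-en-2-yl]oxy}triethylsilane | CC(C)=CC[C@H](CC#C)C(C)(C)O[Si](CC)(CC)CC | intermediate
12 | lithium acetylide of 11 | CC(C)=CC[C@H](CC#C[Li])C(C)(C)O[Si](CC)(CC)CC | intermediate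
13 | lithium ynolate from 12 | CC(C)=CC[C@H](CC#CO[Li])C(C)(C)O[Si](CC)(CC)CC | intermediate
14 | (4R)-7-methyl-4-{2-[(triethylsilyl)oxy]propan-2-yl}-1-[(triisopropylsilyl)oxy]oct-6-en-1-yne | CC(C)=CC[C@H](CC#CO[Si](C(C)C)(C(C)C)C(C)C)C(C)(C)O[Si](CC)(CC)CC | intermediate
15 | butane-2,3-dione | CC(=O)C(C)=O | starting material
16 | potassium enolate of butane-2,3-dione | CC(=O)C(=C)O[K] | intermediate
17 | 3-(methoxymethoxy)but-3-en-2-one | COCOC(=C)C(C)=O | intermediate
18 | lithium enolate of 17 | COCOC(=C)C(=C)O[Li] | intermediate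
19 | 1,1,1-trifluoro-5-(methoxymethoxy)hex-5-ene-2,4-dione | COCOC(=C)C(=O)CC(=O)C(F)(F)F | intermediate
20 | 1-diazo-3-(methoxymethoxy)but-3-en-2-one | COCOC(=C)C(=O)C=[N+]=[N-] | intermediate
21 | 3-(methoxymethoxy)buta-1,3-dien-1-one (vinylketene) | COCOC(=C)C=C=O | intermediate
22 | 4-[1-(methoxymethoxy)ethenyl]-2-SC-3-[(triisopropylsilyl)oxy]cyclobut-2-en-1-one (both epimers at C4) | CC(C)=CC[C@H](CC1=C(O[Si](C(C)C)(C(C)C)C(C)C)C(C(=C)OCOC)C1=O)C(C)(C)O[Si](CC)(CC)CC | intermediate
23 | (3E)-5-(methoxymethoxy)-2-SC-3-[(triisopropylsilyl)oxy]hexa-1,3,5-trien-1-one (ketene carbon and vinyl group cis) | CC(C)=CC[C@H](CC(=C=O)/C(O[Si](C(C)C)(C(C)C)C(C)C)=C\C(=C)OCOC)C(C)(C)O[Si](CC)(CC)CC | intermediate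
24 | 5-(methoxymethoxy)-2-SC-3-[(triisopropylsilyl)oxy]cyclohexa-2,4-dien-1-one | CC(C)=CC[C@H](CC1=C(O[Si](C(C)C)(C(C)C)C(C)C)C=C(OCOC)CC1=O)C(C)(C)O[Si](CC)(CC)CC | intermediate
25 | 5-(methoxymethoxy)-2-[(2R)-5-methyl-2-{2-[(triethylsilyl)oxy]propan-2-yl}hex-4-en-1-yl]-3-[(triisopropylsilyl)oxy]phenol | CC(C)=CC[C@H](Cc1c(O[Si](C(C)C)(C(C)C)C(C)C)cc(OCOC)cc1O)C(C)(C)O[Si](CC)(CC)CC | intermediate
26 | 2-(hydroxymethyl)-3-(methoxymethoxy)-6-SC-5-[(triisopropylsilyl)oxy]phenol | CC(C)=CC[C@H](Cc1c(O[Si](C(C)C)(C(C)C)C(C)C)cc(OCOC)c(CO)c1O)C(C)(C)O[Si](CC)(CC)CC | intermediate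
27 | 2-hydroxy-6-(methoxymethoxy)-3-SC-4-[(triisopropylsilyl)oxy]benzaldehyde | CC(C)=CC[C@H](Cc1c(O[Si](C(C)C)(C(C)C)C(C)C)cc(OCOC)c(C=O)c1O)C(C)(C)O[Si](CC)(CC)CC | intermediate
28 | 2-(1-hydroxyethyl)-3-(methoxymethoxy)-6-SC-5-[(triisopropylsilyl)oxy]phenol (both carbinol epimers) | CC(C)=CC[C@H](Cc1c(O[Si](C(C)C)(C(C)C)C(C)C)cc(OCOC)c(C(C)O)c1O)C(C)(C)O[Si](CC)(CC)CC | intermediate
29 | 1-{2-hydroxy-6-(methoxymethoxy)-3-SC-4-[(triisopropylsilyl)oxy]phenyl}ethan-1-one | CC(C)=CC[C@H](Cc1c(O[Si](C(C)C)(C(C)C)C(C)C)cc(OCOC)c(C(C)=O)c1O)C(C)(C)O[Si](CC)(CC)CC | intermediate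
30 | 1-[2,4-dihydroxy-6-(methoxymethoxy)-3-SC-phenyl]ethan-1-one (present as its tetrabutylammonium 4-phenoxide) | CC(C)=CC[C@H](Cc1c(O)cc(OCOC)c(C(C)=O)c1O)C(C)(C)O[Si](CC)(CC)CC | intermediate
31 | 1-[2-hydroxy-4,6-bis(methoxymethoxy)-3-SC-phenyl]ethan-1-one | CC(C)=CC[C@H](Cc1c(OCOC)cc(OCOC)c(C(C)=O)c1O)C(C)(C)O[Si](CC)(CC)CC | intermediate
32 | 2,4,6-trihydroxybenzaldehyde | O=Cc1c(O)cc(O)cc1O | starting material
33 | 2,4,6-tris(methoxymethoxy)benzaldehyde | COCOc1cc(OCOC)c(C=O)c(OCOC)c1 | intermediate
34 | 3-hydroxy-1-[2-hydroxy-4,6-bis(methoxymethoxy)-3-SC-phenyl]-3-[2,4,6-tris(methoxymethoxy)phenyl]propan-1-one | CC(C)=CC[C@H](Cc1c(OCOC)cc(OCOC)c(C(=O)CC(O)c2c(OCOC)cc(OCOC)cc2OCOC)c1O)C(C)(C)O[Si](CC)(CC)CC | intermediate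
35 | (E)-1-[2-hydroxy-4,6-bis(methoxymethoxy)-3-SC-phenyl]-3-[2,4,6-tris(methoxymethoxy)phenyl]prop-2-en-1-one | CC(C)=CC[C@H](Cc1c(OCOC)cc(OCOC)c(C(=O)/C=C/c2c(OCOC)cc(OCOC)cc2OCOC)c1O)C(C)(C)O[Si](CC)(CC)CC | intermediate
36 | (2S)-5,7-bis(methoxymethoxy)-8-SC-2-[2,4,6-tris(methoxymethoxy)phenyl]-2,3-dihydro-4H-chromen-4-one | CC(C)=CC[C@H](Cc1c(OCOC)cc(OCOC)c2c1O[C@H](c1c(OCOC)cc(OCOC)cc1OCOC)CC2=O)C(C)(C)O[Si](CC)(CC)CC | intermediate
37 | (2S)-5,7-dihydroxy-8-[(2R)-2-(2-hydroxypropan-2-yl)-5-methylhex-4-en-1-yl]-2-(2,4,6-trihydroxyphenyl)-2,3-dihydro-4H-chromen-4-one | CC(C)=CC[C@H](Cc1c(O)cc(O)c2c1O[C@H](c1c(O)cc(O)cc1O)CC2=O)C(C)(C)O | target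

**Step count**

Total: 17 steps. Longest linear sequence: 14 steps (steps 1–6, 9–13 and 15–17, from pent-4-ynoic acid).

**Steps most likely to fail, with fallbacks**

Step 9. The vinylketene may be lost under irradiation (photodegradation, dimerisation) before the siloxyalkyne captures it, and the phenol may be acylated by ketene that is still being generated. The fallback makes the same vinylketene in the dark. Methyl acetoacetate is O-alkylated (NaH, MOMCl, THF) to methyl (E)-3-(methoxymethoxy)but-2-enoate F1. Saponification (KOH, MeOH/H2O) gives potassium (E)-3-(methoxymethoxy)but-2-enoate F2, isolated as the salt to spare the enol acetal. Oxalyl chloride (cat. DMF, CH2Cl2, 0 °C) then gives (E)-3-(methoxymethoxy)but-2-enoyl chloride F3. Slow addition of F3 to 14 and Et3N in toluene at rt should give vinylketene 21 by 1,4-dehydrochlorination and cyclobutenone 22 by [2+2] addition. After the ammonium salt is filtered off, heating at 80 °C should complete the electrocyclic cascade. The fallback sets out from siloxyalkyne 14 and comes back to the route at phenol 25.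

Step 16. Facial selectivity at the beta-carbon may be poor, since that carbon is flanked by a 2,6-disubstituted, electron-rich aryl group, and reversible ring opening under the basic catalyst may erode the C2 configuration. The fallback closes ring C without stereocontrol and then resolves. Chalcone 35 is cyclised with NaOAc in EtOH at reflux to 5,7-bis(methoxymethoxy)-8-SC-2-[2,4,6-tris(methoxymethoxy)phenyl]-2,3-dihydro-4H-chromen-4-one as both C2 epimers F4. Noyori-type asymmetric transfer hydrogenation (Cp*RhCl[(R,R)-TsDPEN] or its enantiomer, whichever consumes the 2R epimer; HCO2H/Et3N, EtOAc, rt) is then run as a kinetic resolution. It should reduce the 2R epimer to (2R,4R)-5,7-bis(methoxymethoxy)-8-SC-2-[2,4,6-tris(methoxymethoxy)phenyl]-3,4-dihydro-2H-chromen-4-ol F5, the cis-flavan-4-ol, which is separated by chromatography. The fallback sets out from chalcone 35 and comes back to the route at flavanone 36.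

Step 17. Under Brønsted acid the tertiary alcohol may ionise (cyclisation onto O7 to a chroman, or elimination), and the C2–O1 bond, benzylic to a phloroglucinol ring, may open and reclose with loss of configuration. The fallback replaces acid hydrolysis by silyl transfer under buffered conditions. Flavanone 36 is treated with TMSOTf and 2,2′-bipyridyl (MeCN, 0 °C → rt), which should convert the five aryl MOM ethers into aryl trimethylsilyl ethers and give (2S)-8-SC-5,7-bis[(trimethylsilyl)oxy]-2-{2,4,6-tris[(trimethylsilyl)oxy]phenyl}-2,3-dihydro-4H-chromen-4-one F6. Without purification, HF·pyridine (THF/pyridine, 0 °C) should then remove all silyl groups, the triethylsilyl ether included. The fallback sets out from flavanone 36 and comes back to the route at target 37.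

**Further compounds**

F1 | step 9 | methyl (E)-3-(methoxymethoxy)but-2-enoate | COCO/C(C)=C/C(=O)OC
F2 | step 9 | potassium (E)-3-(methoxymethoxy)but-2-enoate | COCO/C(C)=C/C(=O)[O-].[K+]
F3 | step 9 | (E)-3-(methoxymethoxy)but-2-enoyl chloride | COCO/C(C)=C/C(Cl)=O
F4 | step 16 | 5,7-bis(methoxymethoxy)-8-SC-2-[2,4,6-tris(methoxymethoxy)phenyl]-2,3-dihydro-4H-chromen-4-one, both C2 epimers | CC(C)=CC[C@H](Cc1c(OCOC)cc(OCOC)c2c1OC(c1c(OCOC)cc(OCOC)cc1OCOC)CC2=O)C(C)(C)O[Si](CC)(CC)CC
F5 | step 16 | (2R,4R)-5,7-bis(methoxymethoxy)-8-SC-2-[2,4,6-tris(methoxymethoxy)phenyl]-3,4-dihydro-2H-chromen-4-ol | CC(C)=CC[C@H](Cc1c(OCOC)cc(OCOC)c2c1O[C@@H](c1c(OCOC)cc(OCOC)cc1OCOC)C[C@H]2O)C(C)(C)O[Si](CC)(CC)CC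
F6 | step 17 | (2S)-8-SC-5,7-bis[(trimethylsilyl)oxy]-2-{2,4,6-tris[(trimethylsilyl)oxy]phenyl}-2,3-dihydro-4H-chromen-4-one | CC(C)=CC[C@H](Cc1c(O[Si](C)(C)C)cc(O[Si](C)(C)C)c2c1O[C@H](c1c(O[Si](C)(C)C)cc(O[Si](C)(C)C)cc1O[Si](C)(C)C)CC2=O)C(C)(C)O[Si](CC)(CC)CC
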